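The route rests on cutting the C3–C4 bond of the pyranone ring. That ring bears the bridging CH2 on C3, next to the lactone carbonyl C2. C3 is therefore the alpha-carbon of a 3-arylpropanoyl group bound to O1, while C4, C5 (methyl) and C6 (ethyl) are the unchanged backbone of a 2-methyl-3-oxopentanoate. The precursor is thus the Z enol ester formed between that keto ester and a chromenylpropanoic acid whose two phenols carry methoxymethyl groups. One base-induced intramolecular Claisen (Dieckmann) condensation forms C3–C4, closes the pyranone and delivers its complete substitution pattern. Mild acid then frees the phenols.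

Key step: step 9

Assumption: the target has no stereocentre, so the only stereochemical element to control is the Z double bond of the enol ester. The keto ester is used as the racemate because its stereocentre disappears on enolisation.

Step 1
Reactants: 1 phloroglucinol; 2 2-methylpropanoyl chloride
Product: 3 2-methyl-1-(2,4,6-trihydroxyphenyl)propan-1-one
Conditions: AlCl3 (3.5 equiv), PhNO2/CH2Cl2, 0 → 45 °C; aq. HCl work-up
Reagents that add atoms: 2-methylpropanoyl chloride (2), CC(C)C(Cl)=O
Why: Friedel–Crafts C-acylation of the symmetrical, highly activated ring can give only one regioisomer, and the chelated aryl ketone formed is deactivated enough to stop at monoacylation.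

Step 2
Reactants: 3 2-methyl-1-(2,4,6-trihydroxyphenyl)propan-1-one; 4 3-chloro-3-methylbut-1-yne
Product: 5 1-{2,6-dihydroxy-4-[(2-methylbut-3-yn-2-yl)oxy]phenyl}-2-methylpropan-1-one
Conditions: K2CO3 (1.2 equiv), KI (10 mol %), CuI (5 mol %), acetone, 55 °C
Reagents that add atoms: 3-chloro-3-methylbut-1-yne (4), CC(C)(Cl)C#C
Why: Copper-assisted Williamson-type etherification of a phenoxide with a tertiary propargylic chloride should occur at the 4-OH, which is the most acidic hydroxyl and the only one not hydrogen-bonded to the ketone, while the small excess of base leaves the two chelated hydroxyls un-ionised.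

Step 3
Reactants: 5 1-{2,6-dihydroxy-4-[(2-methylbut-3-yn-2-yl)oxy]phenyl}-2-methylpropan-1-one
Product: 7 2,4-dihydroxy-6-[(2-methylbut-3-yn-2-yl)oxy]-3-(2-methylpropanoyl)benzaldehyde, via iminium chloride 6 (not isolated)
Conditions: POCl3 (1.5 equiv), DMF, 0 °C → rt; then ice-water
Reagents that add atoms: N,N-dimethylformamide, CN(C)C=O (formyl carbon, and the Me2N group of 6); water, O (formyl oxygen); POCl3, O=P(Cl)(Cl)Cl (chloride of 6 only)
Why: Vilsmeier–Haack formylation attacks one of the two equivalent free positions of the still strongly activated ring, the first formyl group deactivates it against a second attack, and DMF buffers the HCl so that the tertiary propargyl ether, whose ionisation is retarded by the alkynyl group, should survive.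

Step 4
Reactants: 7 2,4-dihydroxy-6-[(2-methylbut-3-yn-2-yl)oxy]-3-(2-methylpropanoyl)benzaldehyde
Product: 8 2,4-bis(methoxymethoxy)-6-[(2-methylbut-3-yn-2-yl)oxy]-3-(2-methylpropanoyl)benzaldehyde
Conditions: NaH (2.3 equiv), MOMCl (2.6 equiv), DMF, 0 °C → rt
Reagents that add atoms: chloromethyl methyl ether, COCCl
Why: Williamson-type O-alkylation of both sodium phenoxides with the very reactive chloromethyl ether masks the chelated hydroxyls at this point, so that only one oxygen can close the chromene in step 5, no free ortho-hydroxyl can divert the Knoevenagel adduct of step 6 to a coumarin, and no phenol competes in steps 8 and 9.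

Step 5
Reactants: 8 2,4-bis(methoxymethoxy)-6-[(2-methylbut-3-yn-2-yl)oxy]-3-(2-methylpropanoyl)benzaldehyde
Product: 10 5,7-bis(methoxymethoxy)-2,2-dimethyl-6-(2-methylpropanoyl)-2H-chromene-8-carbaldehyde, via allenylphenol 9 (not isolated)
Conditions: o-xylene, 140 °C
Reagents that add atoms: none
Why: Aromatic propargyl Claisen rearrangement to the only free ortho position gives allenylphenol 9, which closes the 2,2-dimethylchromene by 1,5-hydrogen shift and oxa-6π electrocyclisation, and because the liberated hydroxyl is the only free one, O1 can only be the oxygen para to the ketone.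

Step 6
Reactants: 10 5,7-bis(methoxymethoxy)-2,2-dimethyl-6-(2-methylpropanoyl)-2H-chromene-8-carbaldehyde; 11 Meldrum's acid (2,2-dimethyl-1,3-dioxane-4,6-dione)
Product: 13 5-{[5,7-bis(methoxymethoxy)-2,2-dimethyl-6-(2-methylpropanoyl)-2H-chromen-8-yl]methyl}-2,2-dimethyl-1,3-dioxane-4,6-dione, via arylidene Meldrum's acid 12 (not isolated)
Conditions: Hantzsch ester (1.1 equiv), L-proline (20 mol %), EtOH, rt
Reagents that add atoms: Meldrum's acid (11), CC1(C)OC(=O)CC(=O)O1
Why: In this organocatalytic three-component reductive alkylation a proline-catalysed Knoevenagel condensation gives arylidene 12, whose highly electrophilic C=C bond alone accepts hydride from the Hantzsch ester, so the chromene C3=C4 bond, the aryl ketone and the acetals stay untouched.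

Step 7
Reactants: 13 5-{[5,7-bis(methoxymethoxy)-2,2-dimethyl-6-(2-methylpropanoyl)-2H-chromen-8-yl]methyl}-2,2-dimethyl-1,3-dioxane-4,6-dione
Product: 14 3-[5,7-bis(methoxymethoxy)-2,2-dimethyl-6-(2-methylpropanoyl)-2H-chromen-8-yl]propanoic acid
Conditions: pyridine/H2O (10:1), 100 °C; work-up at pH 4 (citric acid)
Reagents that add atoms: water, O
Why: Hydrolytic opening of the monosubstituted Meldrum's acid and decarboxylation of the resulting malonic acid (the end of a malonic ester synthesis) run in a weakly basic medium that the methoxymethyl ethers and the chromene tolerate.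

Step 8
Reactants: 14 3-[5,7-bis(methoxymethoxy)-2,2-dimethyl-6-(2-methylpropanoyl)-2H-chromen-8-yl]propanoic acid; 15 ethyl 2-methyl-3-oxopentanoate
Product: 18 ethyl (Z)-3-({3-[5,7-bis(methoxymethoxy)-2,2-dimethyl-6-(2-methylpropanoyl)-2H-chromen-8-yl]propanoyl}oxy)-2-methylpent-2-enoate, via acid chloride 16 (not isolated), via sodium enolate 17 (not isolated)
Conditions: 14, Me2C=C(Cl)NMe2 (1.1 equiv), CH2Cl2, 0 °C; separately 15, NaH (1.1 equiv), THF, 0 °C; combine at −78 → 0 °C
Reagents that add atoms: ethyl 2-methyl-3-oxopentanoate (15), CCC(=O)C(C)C(=O)OCC; 1-chloro-N,N,2-trimethylprop-1-en-1-amine, CC(C)=C(Cl)N(C)C (chlorine of 16 only); NaH, [Na+].[H-] (sodium of 17 only)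
Why: This is an O-acylation of a beta-keto ester enolate in which the chloroenamine makes the acid chloride without releasing HCl (safe for the acetals), the alpha-methyl group disfavours C-acylation to a quaternary tricarbonyl compound, and acylation of the U-shaped sodium chelate, as in the Z-selective enol phosphate and enol sulfonate syntheses from such enolates, should place the acyloxy group cis to the ester.

Step 9
Reactants: 18 ethyl (Z)-3-({3-[5,7-bis(methoxymethoxy)-2,2-dimethyl-6-(2-methylpropanoyl)-2H-chromen-8-yl]propanoyl}oxy)-2-methylpent-2-enoate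
Product: 20 3-{[5,7-bis(methoxymethoxy)-2,2-dimethyl-6-(2-methylpropanoyl)-2H-chromen-8-yl]methyl}-6-ethyl-4-hydroxy-5-methyl-2H-pyran-2-one, via lithium pyranolate 19 (not isolated)
Conditions: LiN(SiMe3)2 (3 equiv), THF, −78 °C, slow addition of 18 to the base, then −78 → −20 °C; AcOH quench
Reagents that add atoms: LiN(SiMe3)2, [Li+].C[Si](C)(C)[N-][Si](C)(C)C (lithium of 19 only)
Why: Proposed new method: LiN(SiMe3)2 removes a proton from the unhindered CH2 next to the acyloxy carbonyl, the carbon of the resulting lithium ester enolate adds to the ethyl ester carbonyl that the C5=C6 double bond holds on the same side, and collapse of the adduct with loss of ethoxide gives the pyran-2,4-dione, which is deprotonated at once to the aromatic lithium pyranolate 19, so the condensation cannot run backwards. The closest known reaction types are the Dieckmann-type closures of O-acylsalicylates to 4-hydroxycoumarins, of alpha-acyloxy esters to tetronic acids and of saturated beta-acyloxy esters to 4-hydroxy-5,6-dihydropyranones, whereas an open-chain beta-acyloxy enoate is the untested substrate class. The single ring formed, the pyranone, closes through C3–C4 in the 6-(enolendo)-exo-trig mode, and no stereocentre is created. Site selectivity of enolisation is needed and is secured because the isobutyryl methine is shielded by two ortho methoxymethoxy groups and the C6 ethyl CH2 lies trans to the lithium-binding ester carbonyl, while anions formed there have no feasible ring closure and are returned by proton transfer under the excess base. Rate selectivity is also needed, since the enolate can expel the keto ester enolate (E1cB, ketene formation) and ethoxide can cleave the activated acyl group; the Z geometry places C3 within bonding distance of C4, lithium bridges the enolate and ester oxygens, the low temperature slows fragmentation, and inverse addition into excess base leaves no un-enolised substrate for ethoxide to attack.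

Step 10
Reactants: 20 3-{[5,7-bis(methoxymethoxy)-2,2-dimethyl-6-(2-methylpropanoyl)-2H-chromen-8-yl]methyl}-6-ethyl-4-hydroxy-5-methyl-2H-pyran-2-one
Product: 21 3-{[5,7-dihydroxy-2,2-dimethyl-6-(2-methylpropanoyl)-2H-chromen-8-yl]methyl}-6-ethyl-4-hydroxy-5-methyl-2H-pyran-2-one
Conditions: HCl (2 M in MeOH), rt → 40 °C
Reagents that add atoms: none
Why: Acid-catalysed acetal exchange with methanol removes both methoxymethyl groups, whose cleavage is favoured because each freed hydroxyl becomes hydrogen-bonded to the adjacent ketone, under conditions mild enough for the chromene double bond and the methylene bridge.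

Compound list
1 | phloroglucinol (benzene-1,3,5-triol) | Oc1cc(O)cc(O)c1 | starting material
2 | 2-methylpropanoyl chloride | CC(C)C(Cl)=O | starting material
3 | 2-methyl-1-(2,4,6-trihydroxyphenyl)propan-1-one | CC(C)C(=O)c1c(O)cc(O)cc1O | intermediate
4 | 3-chloro-3-methylbut-1-yne | CC(C)(Cl)C#C | starting material
5 | 1-{2,6-dihydroxy-4-[(2-methylbut-3-yn-2-yl)oxy]phenyl}-2-methylpropan-1-one | CC(C)C(=O)c1c(O)cc(OC(C)(C)C#C)cc1O | intermediate
6 | {2,4-dihydroxy-6-[(2-methylbut-3-yn-2-yl)oxy]-3-(2-methylpropanoyl)phenyl}methylidene(dimethyl)azanium chloride | C[N+](C)=Cc1c(O)c(C(=O)C(C)C)c(O)cc1OC(C)(C)C#C.[Cl-] | intermediate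
7 | 2,4-dihydroxy-6-[(2-methylbut-3-yn-2-yl)oxy]-3-(2-methylpropanoyl)benzaldehyde | O=Cc1c(O)c(C(=O)C(C)C)c(O)cc1OC(C)(C)C#C | intermediate
8 | 2,4-bis(methoxymethoxy)-6-[(2-methylbut-3-yn-2-yl)oxy]-3-(2-methylpropanoyl)benzaldehyde | O=Cc1c(OCOC)c(C(=O)C(C)C)c(OCOC)cc1OC(C)(C)C#C | intermediate
9 | 2-hydroxy-4,6-bis(methoxymethoxy)-3-(3-methylbuta-1,2-dien-1-yl)-5-(2-methylpropanoyl)benzaldehyde | O=Cc1c(OCOC)c(C(=O)C(C)C)c(OCOC)c(C=C=C(C)C)c1O | intermediate
10 | 5,7-bis(methoxymethoxy)-2,2-dimethyl-6-(2-methylpropanoyl)-2H-chromene-8-carbaldehyde | O=Cc1c(OCOC)c(C(=O)C(C)C)c(OCOC)c2C=CC(C)(C)Oc12 | intermediate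
11 | Meldrum's acid (2,2-dimethyl-1,3-dioxane-4,6-dione) | CC1(C)OC(=O)CC(=O)O1 | starting material
12 | 5-{[5,7-bis(methoxymethoxy)-2,2-dimethyl-6-(2-methylpropanoyl)-2H-chromen-8-yl]methylidene}-2,2-dimethyl-1,3-dioxane-4,6-dione | CC1(C)OC(=O)C(=Cc2c(OCOC)c(C(=O)C(C)C)c(OCOC)c3C=CC(C)(C)Oc23)C(=O)O1 | intermediate
13 | 5-{[5,7-bis(methoxymethoxy)-2,2-dimethyl-6-(2-methylpropanoyl)-2H-chromen-8-yl]methyl}-2,2-dimethyl-1,3-dioxane-4,6-dione | CC1(C)OC(=O)C(Cc2c(OCOC)c(C(=O)C(C)C)c(OCOC)c3C=CC(C)(C)Oc23)C(=O)O1 | intermediate
14 | 3-[5,7-bis(methoxymethoxy)-2,2-dimethyl-6-(2-methylpropanoyl)-2H-chromen-8-yl]propanoic acid | OC(=O)CCc1c(OCOC)c(C(=O)C(C)C)c(OCOC)c2C=CC(C)(C)Oc12 | intermediate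
15 | ethyl 2-methyl-3-oxopentanoate (racemic) | CCC(=O)C(C)C(=O)OCC | starting material
16 | 3-[5,7-bis(methoxymethoxy)-2,2-dimethyl-6-(2-methylpropanoyl)-2H-chromen-8-yl]propanoyl chloride | ClC(=O)CCc1c(OCOC)c(C(=O)C(C)C)c(OCOC)c2C=CC(C)(C)Oc12 | intermediate
17 | sodium (Z)-1-ethoxy-2-methyl-1-oxopent-2-en-3-olate | CC/C([O-])=C(\C)C(=O)OCC.[Na+] | intermediate
18 | ethyl (Z)-3-({3-[5,7-bis(methoxymethoxy)-2,2-dimethyl-6-(2-methylpropanoyl)-2H-chromen-8-yl]propanoyl}oxy)-2-methylpent-2-enoate | CC/C(OC(=O)CCc1c(OCOC)c(C(=O)C(C)C)c(OCOC)c2c1OC(C)(C)C=C2)=C(\C)C(=O)OCC | intermediate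
19 | lithium 3-{[5,7-bis(methoxymethoxy)-2,2-dimethyl-6-(2-methylpropanoyl)-2H-chromen-8-yl]methyl}-6-ethyl-5-methyl-2-oxo-2H-pyran-4-olate | CCc1oc(=O)c(Cc2c(OCOC)c(C(=O)C(C)C)c(OCOC)c3c2OC(C)(C)C=C3)c([O-])c1C.[Li+] | intermediate
20 | 3-{[5,7-bis(methoxymethoxy)-2,2-dimethyl-6-(2-methylpropanoyl)-2H-chromen-8-yl]methyl}-6-ethyl-4-hydroxy-5-methyl-2H-pyran-2-one | CCc1oc(=O)c(Cc2c(OCOC)c(C(=O)C(C)C)c(OCOC)c3c2OC(C)(C)C=C3)c(O)c1C | intermediate
21 | 3-{[5,7-dihydroxy-2,2-dimethyl-6-(2-methylpropanoyl)-2H-chromen-8-yl]methyl}-6-ethyl-4-hydroxy-5-methyl-2H-pyran-2-one | CCc1oc(=O)c(Cc2c(O)c(C(=O)C(C)C)c(O)c3c2OC(C)(C)C=C3)c(O)c1C | target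

Total step count: 10. Longest linear sequence: 10 steps (1 to 21).

Steps most likely to fail

**Step 9.** The ester enolate may fragment to a ketene and the keto ester enolate, or ethoxide may strip the activated acyl group, faster than the ring closes. The fallback uses known chemistry, sets out from aldehyde 10 and comes back at 20. It makes the C3–CH2 bond on a preformed pyranone instead of the C3–C4 bond.
- The dianion of commercial methyl 3-oxopentanoate (NaH, then n-BuLi, THF, 0 °C) is acylated at its gamma-carbon with N-methoxy-N-methylpropanamide to give methyl 4-methyl-3,5-dioxoheptanoate F1.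
- DBU in toluene at reflux lactonises this to 6-ethyl-4-hydroxy-5-methyl-2H-pyran-2-one F2.
- A three-component reductive alkylation of F2 with 10 and Hantzsch ester (L-proline cat., CH2Cl2, rt) should then deliver 20. This reaction is established for 4-hydroxypyranones and 4-hydroxycoumarins.

**Step 8.** Competing C-acylation, or opening of the sodium chelate before acylation, would erode the Z geometry. The fallback sets out from 14 and 15 and comes back at 18. It replaces the metal enolate and acid chloride pair by a silyl enol ether and an acyl fluoride.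
- Acid 14 with cyanuric fluoride and pyridine (CH2Cl2, −10 °C) gives 3-[5,7-bis(methoxymethoxy)-2,2-dimethyl-6-(2-methylpropanoyl)-2H-chromen-8-yl]propanoyl fluoride F3.
- Keto ester 15 with NaH and then Me3SiCl (THF, 0 °C) gives ethyl (Z)-2-methyl-3-[(trimethylsilyl)oxy]pent-2-enoate F4. This compound is distillable, so its geometry can be checked and purified before the valuable acid is committed.
- Catalytic anhydrous Bu4NF (THF, −78 → 0 °C) then triggers the known fluoride-catalysed O-acylation of the silyl enol ether by the acyl fluoride, and chromatography removes any E isomer.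

**Step 2.** Alkylation at carbon, at a second hydroxyl, or premature rearrangement of the ether may take over. The fallback sets out from 3 and comes back at 10. It builds the chromene by condensation instead of by ether rearrangement.
- Compound 3 and 3-methylbut-2-enal in pyridine at 110 °C undergo a Knoevenagel condensation and oxa-6π electrocyclisation cascade, which is expected to close preferentially on the non-chelated oxygen. This gives 1-(5,7-dihydroxy-2,2-dimethyl-2H-chromen-6-yl)-2-methylpropan-1-one F5, which must be separated from its regioisomer closed on an ortho oxygen.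
- Vilsmeier–Haack formylation (POCl3, DMF) at the one free ring position gives 5,7-dihydroxy-2,2-dimethyl-6-(2-methylpropanoyl)-2H-chromene-8-carbaldehyde F6.
- NaH and MOMCl in DMF convert this into 10.

Further compounds
F1 | step 9 | methyl 4-methyl-3,5-dioxoheptanoate | CCC(=O)C(C)C(=O)CC(=O)OC
F2 | step 9 | 6-ethyl-4-hydroxy-5-methyl-2H-pyran-2-one | CCc1oc(=O)cc(O)c1C
F3 | step 8 | 3-[5,7-bis(methoxymethoxy)-2,2-dimethyl-6-(2-methylpropanoyl)-2H-chromen-8-yl]propanoyl fluoride | FC(=O)CCc1c(OCOC)c(C(=O)C(C)C)c(OCOC)c2C=CC(C)(C)Oc12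
F4 | step 8 | ethyl (Z)-2-methyl-3-[(trimethylsilyl)oxy]pent-2-enoate | CC/C(O[Si](C)(C)C)=C(\C)C(=O)OCC
F5 | step 2 | 1-(5,7-dihydroxy-2,2-dimethyl-2H-chromen-6-yl)-2-methylpropan-1-one | CC(C)C(=O)c1c(O)cc2OC(C)(C)C=Cc2c1O
F6 | step 2 | 5,7-dihydroxy-2,2-dimethyl-6-(2-methylpropanoyl)-2H-chromene-8-carbaldehyde | O=Cc1c(O)c(C(=O)C(C)C)c(O)c2C=CC(C)(C)Oc12
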